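## The problem

The target is a 3-methyl-1H-isochromen-1-one (ring positions C1 to C8a; ring A is C4a, C5, C6, C7, C8, C8a). Ring A carries a free hydroxyl at C6, a methoxy group at C8 peri to the lactone carbonyl, and at C5 a methylene bridge to ring B. Ring B is a 1,2,3,5-tetrasubstituted benzene (C1' bears the bridge, C2' OMe, C4' OH, C6' CH2OMe). There is no stereocentre, so every difficulty is one of regiochemistry.

On ring A the oxygen pattern is the reverse of what alkylation of a 6,8-diol gives, because the 8-hydroxyl is chelated to C1=O and is methylated last. On ring B the bridge carbon must sit between the methoxy-bearing and the methoxymethyl-bearing carbons and para to the phenol, a site that electrophilic substitution does not single out. The bridge joins two ring carbons that each have two ortho substituents, so a late Friedel–Crafts union would be slow and could not tell C5 from C7.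

The lactone (an enol ester), the benzylic methyl ether and the two electron-rich rings do not tolerate hydroxide, boron trihalides or strong oxidants, so the last steps must be mild.

The enabling feature is that C1, O2, C3 with its methyl, C4, C4a, C8a, C8 with its oxygen and C7 are all present in dehydroacetic acid. Its C4a=C8a bond holds C8 and the future C5 cis. Ring A then lacks only C5, C6 and the C6–C7 bond, which a ketene at C6 can form with an enol ether carbon C7 by six-electron electrocyclization.

## Retrosynthesis

**22 from 21 (O–Si of the ring B phenol).** The last operation is removal of a triisopropylsilyl ether. An acetal protecting group would need acid at the end and, earlier, would steer metalation of ring B to the wrong carbon. The bulky silyl ether is inert to carbonate bases, zerovalent palladium and acylating agents, and buffered fluoride leaves the lactone and the benzylic ether alone. The forward step only has to be chemoselective.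

**21 from 17 (C6–C7, ring A).** Ring A is opened at C6–C7 to the acid 17, in which C6 is a carboxyl carbon and C7 the CH2 terminus of a methyl enol ether. Cutting the same bond in Claisen polarity (ester plus methyl ketone) would give a 6,8-diol and force methylation of the chelated 8-OH beside a free 6-OH. The ketene/enol ether pairing delivers 8-OMe and 6-OH directly. The precursor has one ring fewer and no hexasubstituted benzene. The forward reaction must generate a ketene (via 18 and 19) without protonating the enol ether and must close at carbon (via 20).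

**17 from 15 (C5–CO2 and the allyl esters).** A second carboxyl group is added at C5 and both acids are masked as allyl esters. The malonate makes C5 a soft carbon nucleophile for the two C–C bonds that follow. Allyl esters are cleaved by zerovalent palladium in a basic medium, the one ester cleavage that the enol ether and the pyranone both survive. The forward step must stop after loss of one CO2 (via 16) and keep the acid as a salt.

**15 from 14 and 8 (C5–CH2 of the bridge).** The two halves are joined by alkylation of the stabilized anion of 14 with the benzylic bromide 8, so no arene–arene regiochemistry arises. The reverse order (benzylmalonate first, then substitution at C4) would ask a tertiary carbanion to attack a hindered ring carbon. The cut divides the molecule into two fragments of similar size.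

**14 from 12 and 13 (C4a–C5).** The malonate carbon is attached by addition–elimination of the anion of diallyl malonate 13 at C4 of the 4-chloropyranone 12. The lactone carbonyl activates C4 and chloride loss makes the step irreversible.

**12 from 10, and 10 from 9 (O–CH3 of the enol ether; C4–Cl).** The enol ether is made before any ester is present. With an acetyl group beside the malonate, any acetyl enolate would close onto an ester by Claisen condensation and form C6–C7 with both oxygens unprotected. The price is that C4 of 12 is no longer activated by an acyl group. Chloride 10 comes from commercial dehydroacetic acid 9 in one step. The forward methylation must go to oxygen, not carbon.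

**8 from 7, 6 and 4 (C1'–C of the bridge).** The bridge carbon is introduced as a formyl group by directed metalation of 4 (via 5), then reduced (7) and brominated (8). Electrophilic substitution would not distinguish the two positions ortho to the side chain. Metalation does, because only one site lies between two coordinating groups (OMe and CH2OMe) and the silyl ether shields its own ortho positions.

**4 from 3, 2 and 1.** Benzylic O-methylation, ester reduction and silylation lead back to commercial methyl 3-hydroxy-5-methoxybenzoate 1, in which the two ring B oxygens are already differentiated.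

## Roads not taken

**Alternative 1:** The cut removes both carbon substituents of ring A (C1–C8a and C4–C4a) from a fully oxygenated arene. In the forward step a hindered lithium amide converts the aryl bromide A2 into the C4a–C8a aryne, which inserts into a C–C bond of lithiated dimethyl malonate A3 to give the homophthalate A1.
- Merits: insertion of arynes into the C–C bond of β-dicarbonyl compounds is an established reaction, the route is convergent, and the 8-OMe group directs the nucleophile to the distal carbon C4a as required.
- Weak points: no ring is closed, and C3 with its methyl still has to be added by acylation, cyclization and decarboxylation. A2 is a pentasubstituted arene whose synthesis moves the crowded diarylmethane and the 6-O/8-O differentiation to an earlier stage. The nucleophile must bond next to the bulky C5 benzyl group. The strong base meets a doubly benzylic CH2.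
- Comparison: the key step of this road is better precedented than the chosen one, and that is a real advantage. The chosen plan sets against it a ring-forming step that creates ring A with its oxygens already differentiated, from a commercial template holding eight of the ring atoms.

**Alternative 2:** The cut is C4a–C8a; ring A is unfolded into a keto side chain on the 4-methoxy-2-pyranone A5. In the forward step Mg(OMe)2 in methanol opens the lactone, the dienolate carbon C8a adds to the C4a ketone and water is lost, giving the benzoate A4. Ketal hydrolysis and lactonization would follow.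
- Merits: the step is biomimetic and well precedented. The 8-OMe comes from the pyranone methoxy group and the 6-OH from the ring oxygen, so the oxygens are differentiated as cleanly as in the chosen plan. The ring B benzyl group is already on C5.
- Weak points: A5 is a branched polycarbonyl chain that has to be built by acylating a pyranone side-chain anion carrying the bulky benzyl branch. The opened chain has several enolizable sites and other aldol or Claisen closures are possible. Two further steps are needed to reach the lactone.
- Comparison: in precedent this road is at least as good as the chosen one, and in oxygen differentiation it is equal. The chosen plan answers with a shorter assembly of the precursor (substitution on a commercial pyranone, then malonate alkylation) and a closure that has no competing aldol modes.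

**Alternative 3:** The cut removes two bonds of ring B. In the forward step the ynone A7 on C5 of a finished isocoumarin reacts with the diene A8 in a Diels–Alder reaction; loss of methanol and of the silyl group gives the phenol A6.
- Merits: the ring B pattern (2'-OMe, 4'-OH, 6'-CH2OMe) is set in one step with regiochemistry fixed by the polarized diene. This is better than the directed metalation the chosen plan needs for ring B.
- Weak points: the bridge arrives as a diaryl ketone flanked by four ortho substituents and must be deoxygenated late, beside a lactone, the C3=C4 bond and a benzylic methyl ether. Ring A, its C5 acylation and the 6-O/8-O differentiation must all be solved beforehand.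
- Comparison: this road is superior for ring B but leaves ring A and an extra redox step open. The chosen plan carries the bridge at the CH2 level from the start and solves ring A in its key step.

Key step: step 12

Remark: acid 17 is carried forward as its triethylammonium salt; the compound list shows the free acid.

**Step 1**
Reactants: 1 methyl 3-hydroxy-5-methoxybenzoate
Product: 2 methyl 3-methoxy-5-{[tri(propan-2-yl)silyl]oxy}benzoate
Conditions: iPr3SiCl, imidazole, DMF, rt
Reagents that add atoms: chlorotri(propan-2-yl)silane, CC(C)[Si](Cl)(C(C)C)C(C)C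
Why: Silylation of a phenol; the bulky silyl ether neither directs nor allows lithiation at its ortho positions in step 4 and is removed by fluoride at the end.

**Step 2**
Reactants: 2 methyl 3-methoxy-5-{[tri(propan-2-yl)silyl]oxy}benzoate
Product: 3 (3-methoxy-5-{[tri(propan-2-yl)silyl]oxy}phenyl)methanol
Conditions: iBu2AlH, CH2Cl2, −78 °C to 0 °C
Reagents that add atoms: none
Why: Hydride reduction of a benzoate to the benzylic alcohol; the aryl silyl ether should tolerate iBu2AlH at low temperature.

**Step 3**
Reactants: 3 (3-methoxy-5-{[tri(propan-2-yl)silyl]oxy}phenyl)methanol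
Product: 4 [3-methoxy-5-(methoxymethyl)phenoxy]tri(propan-2-yl)silane
Conditions: MeI, NaH, THF, 0 °C to rt
Reagents that add atoms: iodomethane, CI
Why: Williamson ether synthesis; MeI is present before the base so that the alkoxide is trapped before it can attack silicon.

**Step 4**
Reactants: 4 [3-methoxy-5-(methoxymethyl)phenoxy]tri(propan-2-yl)silane
Product: 6 2-methoxy-6-(methoxymethyl)-4-{[tri(propan-2-yl)silyl]oxy}benzaldehyde, via aryllithium 5 (not isolated)
Conditions: n-BuLi, TMEDA, Et2O, 0 °C; DMF, −78 °C to rt; H2O
Reagents that add atoms: N,N-dimethylformamide, CN(C)C=O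
Why: Directed ortho-metalation; the carbon between OMe and CH2OMe is the only position flanked by two coordinating groups, the positions next to the silyl ether are shielded, and DMF formylates the aryllithium.

**Step 5**
Reactants: 6 2-methoxy-6-(methoxymethyl)-4-{[tri(propan-2-yl)silyl]oxy}benzaldehyde
Product: 7 [2-methoxy-6-(methoxymethyl)-4-{[tri(propan-2-yl)silyl]oxy}phenyl]methanol
Conditions: NaBH4, MeOH, 0 °C
Reagents that add atoms: none
Why: Borohydride reduction of an aryl aldehyde; nothing else in the molecule is reducible under these conditions.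

**Step 6**
Reactants: 7 [2-methoxy-6-(methoxymethyl)-4-{[tri(propan-2-yl)silyl]oxy}phenyl]methanol
Product: 8 [4-(bromomethyl)-3-methoxy-5-(methoxymethyl)phenoxy]tri(propan-2-yl)silane
Conditions: CBr4, PPh3, CH2Cl2, 0 °C; used at once
Reagents that add atoms: tetrabromomethane, BrC(Br)(Br)Br
Why: Appel reaction under neutral conditions; the electron-rich benzylic bromide is not stored because ionization, self-alkylation or closure onto the neighbouring ether oxygen would erode it.

**Step 7**
Reactants: 9 dehydroacetic acid (3-acetyl-4-hydroxy-6-methyl-2H-pyran-2-one)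
Product: 10 3-acetyl-4-chloro-6-methyl-2H-pyran-2-one
Conditions: POCl3, Et3N, CH2Cl2, 0 °C to 40 °C
Reagents that add atoms: phosphoryl chloride, O=P(Cl)(Cl)Cl
Why: Conversion of a vinylogous acid into the vinylogous acid chloride, as is usual for 4-hydroxy-2-pyranones and 4-hydroxycoumarins.

**Step 8**
Reactants: 10 3-acetyl-4-chloro-6-methyl-2H-pyran-2-one
Product: 12 4-chloro-3-(1-methoxyethenyl)-6-methyl-2H-pyran-2-one, via potassium enolate 11 (not isolated)
Conditions: KN(SiMe3)2, THF–DMPU, −78 °C (10 added to the base); MeOTf, −78 °C; Et3N quench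
Reagents that add atoms: methyl trifluoromethanesulfonate, COS(=O)(=O)C(F)(F)F
Why: O-Alkylation of a potassium enolate by a hard methylating agent in a dipolar medium; inverse addition keeps neutral 10 away from its enolate, and no ester is yet present that the enolate could attack.

**Step 9**
Reactants: 12 4-chloro-3-(1-methoxyethenyl)-6-methyl-2H-pyran-2-one; 13 diallyl malonate (diprop-2-en-1-yl propanedioate)
Product: 14 diprop-2-en-1-yl 2-[3-(1-methoxyethenyl)-6-methyl-2-oxo-2H-pyran-4-yl]propanedioate
Conditions: Cs2CO3, DMF, rt to 50 °C; aq. NaH2PO4 (pH 6) work-up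
Reagents that add atoms: none
Why: Addition–elimination of a malonate anion at C4 of a 4-chloro-2-pyranone (vinylogous acyl substitution); the product is held as its stabilized anion until the mild buffer releases it without harming the enol ether.

**Step 10**
Reactants: 14 diprop-2-en-1-yl 2-[3-(1-methoxyethenyl)-6-methyl-2-oxo-2H-pyran-4-yl]propanedioate; 8 [4-(bromomethyl)-3-methoxy-5-(methoxymethyl)phenoxy]tri(propan-2-yl)silane
Product: 15 diprop-2-en-1-yl 2-[3-(1-methoxyethenyl)-6-methyl-2-oxo-2H-pyran-4-yl]-2-{[2-methoxy-6-(methoxymethyl)-4-{[tri(propan-2-yl)silyl]oxy}phenyl]methyl}propanedioate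
Conditions: K2CO3, DMF, 0 °C to rt
Reagents that add atoms: none
Why: Malonic ester alkylation of a stabilized anion with a reactive benzylic bromide; it sets the quaternary C5 and joins the two halves with no base stronger than carbonate.

**Step 11**
Reactants: 15 diprop-2-en-1-yl 2-[3-(1-methoxyethenyl)-6-methyl-2-oxo-2H-pyran-4-yl]-2-{[2-methoxy-6-(methoxymethyl)-4-{[tri(propan-2-yl)silyl]oxy}phenyl]methyl}propanedioate
Product: 17 2-[3-(1-methoxyethenyl)-6-methyl-2-oxo-2H-pyran-4-yl]-3-[2-methoxy-6-(methoxymethyl)-4-{[tri(propan-2-yl)silyl]oxy}phenyl]propanoic acid (racemic), via malonic diacid 16 (not isolated)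
Conditions: Pd(PPh3)4 (5 mol%), HCO2H (2.1 equiv), Et3N (6 equiv), THF, rt, then 50 °C; filtered through Et3N-treated silica and kept as the Et3NH salt
Reagents that add atoms: none
Why: Tsuji–Trost-type deallylation by zerovalent palladium with formate as hydride donor frees the malonate in a basic medium; the diacid, a vinylogous β-keto acid through the pyranone, should lose one CO2 on gentle warming, and keeping the product as a salt keeps the carboxyl proton away from the enol ether.

**Step 12**
Reactants: 17 2-[3-(1-methoxyethenyl)-6-methyl-2-oxo-2H-pyran-4-yl]-3-[2-methoxy-6-(methoxymethyl)-4-{[tri(propan-2-yl)silyl]oxy}phenyl]propanoic acid (racemic)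
Product: 21 6-hydroxy-8-methoxy-5-{[2-methoxy-6-(methoxymethyl)-4-{[tri(propan-2-yl)silyl]oxy}phenyl]methyl}-3-methyl-1H-isochromen-1-one, via mixed pivalic anhydride 18 (not isolated), via dienylketene 19 (not isolated), via cyclohexadienone 20 (not isolated)
Conditions: t-BuCOCl (1.05 equiv), Et3N (3 equiv), toluene, 0 °C; then added slowly to toluene at 100 °C, high dilution
Reagents that add atoms: none
Why: Proposed new method: Et3N removes the C5 hydrogen of mixed anhydride 18, which is acidified by the acyl group and, vinylogously, by the pyranone carbonyl, and loss of pivalate (E1cB) gives ketene 19 (C6=C5). The ketene, the ring-locked cis C4a=C8a bond and the enol ether C8=C7 form a hexatriene that closes thermally by disrotatory six-electron electrocyclization, making C6–C7 and ring A as cyclohexadienone 20, which tautomerizes to the C6 phenol 21. The closest known reaction type is the benzannulation of dienylketenes to phenols, the ketenes coming from 4-vinylcyclobutenones (Danheiser benzannulation) or from activated 3,5-dienoic acids; a case in which the central double bond belongs to a 2-pyranone and one terminus is an enol ether has not been shown. No stereocentre is formed and the one in 17 is lost at the ketene stage. The step needs closure at carbon C7 and not at oxygen: the acetyl oxygen is methylated, which closes off the oxa-electrocyclization to a second pyranone, and the electron-rich CH2 terminus is polarity-matched to the electrophilic ketene carbon, so that even a stepwise C-acylation of the enol ether by 18 would lead to the same dienone 20. Because C8 enters as a methyl enol ether, 8-OMe and 6-OH are differentiated without any selective methylation. High dilution and slow addition should keep the unimolecular closure ahead of ketene dimerization and of acylation of the new phenol.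

**Step 13**
Reactants: 21 6-hydroxy-8-methoxy-5-{[2-methoxy-6-(methoxymethyl)-4-{[tri(propan-2-yl)silyl]oxy}phenyl]methyl}-3-methyl-1H-isochromen-1-one
Product: 22 6-hydroxy-5-{[4-hydroxy-2-methoxy-6-(methoxymethyl)phenyl]methyl}-8-methoxy-3-methyl-1H-isochromen-1-one
Conditions: Bu4NF, AcOH, THF, 0 °C
Reagents that add atoms: none
Why: Fluoride cleavage of an aryl silyl ether; buffering with AcOH keeps the lactone from basic fluoride, and the benzylic methyl ether is untouched.

## Compound list

1 | methyl 3-hydroxy-5-methoxybenzoate | COC(=O)c1cc(O)cc(OC)c1 | starting material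
2 | methyl 3-methoxy-5-{[tri(propan-2-yl)silyl]oxy}benzoate | COC(=O)c1cc(OC)cc(O[Si](C(C)C)(C(C)C)C(C)C)c1 | intermediate
3 | (3-methoxy-5-{[tri(propan-2-yl)silyl]oxy}phenyl)methanol | OCc1cc(OC)cc(O[Si](C(C)C)(C(C)C)C(C)C)c1 | intermediate
4 | [3-methoxy-5-(methoxymethyl)phenoxy]tri(propan-2-yl)silane | COCc1cc(OC)cc(O[Si](C(C)C)(C(C)C)C(C)C)c1 | intermediate
5 | [2-methoxy-6-(methoxymethyl)-4-{[tri(propan-2-yl)silyl]oxy}phenyl]lithium | [Li]c1c(OC)cc(O[Si](C(C)C)(C(C)C)C(C)C)cc1COC | intermediate
6 | 2-methoxy-6-(methoxymethyl)-4-{[tri(propan-2-yl)silyl]oxy}benzaldehyde | COCc1cc(O[Si](C(C)C)(C(C)C)C(C)C)cc(OC)c1C=O | intermediate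
7 | [2-methoxy-6-(methoxymethyl)-4-{[tri(propan-2-yl)silyl]oxy}phenyl]methanol | COCc1cc(O[Si](C(C)C)(C(C)C)C(C)C)cc(OC)c1CO | intermediate
8 | [4-(bromomethyl)-3-methoxy-5-(methoxymethyl)phenoxy]tri(propan-2-yl)silane | COCc1cc(O[Si](C(C)C)(C(C)C)C(C)C)cc(OC)c1CBr | intermediate
9 | dehydroacetic acid (3-acetyl-4-hydroxy-6-methyl-2H-pyran-2-one) | CC(=O)c1c(O)cc(C)oc1=O | starting material
10 | 3-acetyl-4-chloro-6-methyl-2H-pyran-2-one | CC(=O)c1c(Cl)cc(C)oc1=O | intermediate
11 | potassium 1-(4-chloro-6-methyl-2-oxo-2H-pyran-3-yl)ethen-1-olate | [K+].[O-]C(=C)c1c(Cl)cc(C)oc1=O | intermediate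
12 | 4-chloro-3-(1-methoxyethenyl)-6-methyl-2H-pyran-2-one | COC(=C)c1c(Cl)cc(C)oc1=O | intermediate
13 | diallyl malonate (diprop-2-en-1-yl propanedioate) | C=CCOC(=O)CC(=O)OCC=C | starting material
14 | diprop-2-en-1-yl 2-[3-(1-methoxyethenyl)-6-methyl-2-oxo-2H-pyran-4-yl]propanedioate | COC(=C)c1c(C(C(=O)OCC=C)C(=O)OCC=C)cc(C)oc1=O | intermediate
15 | diprop-2-en-1-yl 2-[3-(1-methoxyethenyl)-6-methyl-2-oxo-2H-pyran-4-yl]-2-{[2-methoxy-6-(methoxymethyl)-4-{[tri(propan-2-yl)silyl]oxy}phenyl]methyl}propanedioate | COC(=C)c1c(C(Cc2c(COC)cc(O[Si](C(C)C)(C(C)C)C(C)C)cc2OC)(C(=O)OCC=C)C(=O)OCC=C)cc(C)oc1=O | intermediate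
16 | 2-[3-(1-methoxyethenyl)-6-methyl-2-oxo-2H-pyran-4-yl]-2-{[2-methoxy-6-(methoxymethyl)-4-{[tri(propan-2-yl)silyl]oxy}phenyl]methyl}propanedioic acid | COC(=C)c1c(C(Cc2c(COC)cc(O[Si](C(C)C)(C(C)C)C(C)C)cc2OC)(C(O)=O)C(O)=O)cc(C)oc1=O | intermediate
17 | 2-[3-(1-methoxyethenyl)-6-methyl-2-oxo-2H-pyran-4-yl]-3-[2-methoxy-6-(methoxymethyl)-4-{[tri(propan-2-yl)silyl]oxy}phenyl]propanoic acid (racemic) | COC(=C)c1c(C(Cc2c(COC)cc(O[Si](C(C)C)(C(C)C)C(C)C)cc2OC)C(O)=O)cc(C)oc1=O | intermediate
18 | 2,2-dimethylpropanoic 2-[3-(1-methoxyethenyl)-6-methyl-2-oxo-2H-pyran-4-yl]-3-[2-methoxy-6-(methoxymethyl)-4-{[tri(propan-2-yl)silyl]oxy}phenyl]propanoic anhydride (racemic) | COC(=C)c1c(C(Cc2c(COC)cc(O[Si](C(C)C)(C(C)C)C(C)C)cc2OC)C(=O)OC(=O)C(C)(C)C)cc(C)oc1=O | intermediate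
19 | 3-(1-methoxyethenyl)-4-{3-[2-methoxy-6-(methoxymethyl)-4-{[tri(propan-2-yl)silyl]oxy}phenyl]-1-oxoprop-1-en-2-yl}-6-methyl-2H-pyran-2-one | COC(=C)c1c(C(Cc2c(COC)cc(O[Si](C(C)C)(C(C)C)C(C)C)cc2OC)=C=O)cc(C)oc1=O | intermediate
20 | 8-methoxy-5-{[2-methoxy-6-(methoxymethyl)-4-{[tri(propan-2-yl)silyl]oxy}phenyl]methyl}-3-methyl-1H-isochromene-1,6(7H)-dione | COC1=C2C(=O)OC(C)=CC2=C(Cc2c(COC)cc(O[Si](C(C)C)(C(C)C)C(C)C)cc2OC)C(=O)C1 | intermediate
21 | 6-hydroxy-8-methoxy-5-{[2-methoxy-6-(methoxymethyl)-4-{[tri(propan-2-yl)silyl]oxy}phenyl]methyl}-3-methyl-1H-isochromen-1-one | COCc1cc(O[Si](C(C)C)(C(C)C)C(C)C)cc(OC)c1Cc1c(O)cc(OC)c2c(=O)oc(C)cc12 | intermediate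
22 | 6-hydroxy-5-{[4-hydroxy-2-methoxy-6-(methoxymethyl)phenyl]methyl}-8-methoxy-3-methyl-1H-isochromen-1-one (CNP0481202.0) | COCc1cc(O)cc(OC)c1Cc1c(O)cc(OC)c2c(=O)oc(C)cc12 | target

## Step count and least certain steps

Total: 13 steps. Longest linear sequence: 10 steps (steps 1 to 6 and 10 to 13, from 1); the pyranone branch (steps 7 to 9) joins at step 10.

**Step 12 (key step).** Ketene formation may stall at the enolate of 18. The ketene may also be lost to dimerization, to acylation of the product phenol or to four-electron closure to a cyclobutenone before C6–C7 forms, and the enol ether may be protonated by triethylammonium pivalate at 100 °C. The fallback is the Claisen polarity for the same bond, all known chemistry. It sets out from 15: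
- Hydrolysis of the enol ether (aqueous oxalic acid, THF) gives the methyl ketone diprop-2-en-1-yl 2-(3-acetyl-6-methyl-2-oxo-2H-pyran-4-yl)-2-{[2-methoxy-6-(methoxymethyl)-4-{[tri(propan-2-yl)silyl]oxy}phenyl]methyl}propanedioate F1.
- NaH in THF brings about Dieckmann condensation of the acetyl enolate with one allyl ester, forming C6–C7 and giving prop-2-en-1-yl 8-hydroxy-5-{[2-methoxy-6-(methoxymethyl)-4-{[tri(propan-2-yl)silyl]oxy}phenyl]methyl}-3-methyl-1,6-dioxo-5,6-dihydro-1H-isochromene-5-carboxylate F2.
- Pd(PPh3)4 and morpholine remove the remaining allyl ester; the β-keto acid loses CO2 and aromatizes to 6,8-dihydroxy-5-{[2-methoxy-6-(methoxymethyl)-4-{[tri(propan-2-yl)silyl]oxy}phenyl]methyl}-3-methyl-1H-isochromen-1-one F3.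
- The unchelated 6-OH is allylated selectively (allyl bromide, K2CO3, acetone) to 8-hydroxy-5-{[2-methoxy-6-(methoxymethyl)-4-{[tri(propan-2-yl)silyl]oxy}phenyl]methyl}-3-methyl-6-(prop-2-en-1-yloxy)-1H-isochromen-1-one F4.
- The chelated 8-OH is methylated (MeI, K2CO3, acetone, reflux) to 8-methoxy-5-{[2-methoxy-6-(methoxymethyl)-4-{[tri(propan-2-yl)silyl]oxy}phenyl]methyl}-3-methyl-6-(prop-2-en-1-yloxy)-1H-isochromen-1-one F5.
- Pd(PPh3)4 and morpholine free the 6-OH, and the route is rejoined at 21.

This line is five steps longer and relies on chelation to tell the two oxygens apart.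

**Step 8.** The enolate may be methylated at carbon, the base may deprotonate the 6-methyl group, or the enolate may condense with the vinylogous acid chloride of a second molecule. The fallback avoids an enolate. From 10, HC(OMe)3 and TsOH in MeOH would give the acetal 4-chloro-3-(1,1-dimethoxyethyl)-6-methyl-2H-pyran-2-one F6. Me3SiOTf and iPr2NEt in CH2Cl2 then eliminate methanol, returning at 12.

**Step 9.** Substitution may be slow because C4 is now activated only by the lactone carbonyl and sits beside the methoxyvinyl group. The malonate may instead attack C6 and open the pyranone. The fallback replaces uncatalysed substitution by a copper-catalysed coupling. From 9, POBr3 would give 3-acetyl-4-bromo-6-methyl-2H-pyran-2-one F7. Enolate O-methylation as in step 8 gives 4-bromo-3-(1-methoxyethenyl)-6-methyl-2H-pyran-2-one F8. Hurtley-type coupling with 13 (CuI, pyridine-2-carboxylic acid, Cs2CO3, 1,4-dioxane) returns at 14.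

**Step 11.** If the carboxylic acid is protonated during isolation it may add across the enol ether to a six-membered pseudo-ester, the enol ether may hydrolyse, or the second carboxyl group may be lost on warming. The fallback is the Claisen line described under step 12, which sets out from 15, returns at 21 and never has a free acid beside the enol ether.

**Step 4.** Metalation may occur at the benzylic CH2 of the methoxymethyl group (followed by Wittig rearrangement) or at the position between OMe and the silyl ether. The fallback uses alkoxide direction and halogen–metal exchange. From 3, two equivalents of n-BuLi with TMEDA lithiate the lithium alkoxide between CH2OLi and OMe, and I2 gives (2-iodo-3-methoxy-5-{[tri(propan-2-yl)silyl]oxy}phenyl)methanol F9. NaH and MeI give [4-iodo-3-methoxy-5-(methoxymethyl)phenoxy]tri(propan-2-yl)silane F10. Exchange with iPrMgCl·LiCl and DMF returns at 6.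

## Further compounds

F1 | step 12 | diprop-2-en-1-yl 2-(3-acetyl-6-methyl-2-oxo-2H-pyran-4-yl)-2-{[2-methoxy-6-(methoxymethyl)-4-{[tri(propan-2-yl)silyl]oxy}phenyl]methyl}propanedioate | CC(=O)c1c(C(Cc2c(COC)cc(O[Si](C(C)C)(C(C)C)C(C)C)cc2OC)(C(=O)OCC=C)C(=O)OCC=C)cc(C)oc1=O
F2 | step 12 | prop-2-en-1-yl 8-hydroxy-5-{[2-methoxy-6-(methoxymethyl)-4-{[tri(propan-2-yl)silyl]oxy}phenyl]methyl}-3-methyl-1,6-dioxo-5,6-dihydro-1H-isochromene-5-carboxylate (racemic) | C=CCOC(=O)C1(Cc2c(COC)cc(O[Si](C(C)C)(C(C)C)C(C)C)cc2OC)C(=O)C=C(O)c2c1cc(C)oc2=O
F3 | step 12 | 6,8-dihydroxy-5-{[2-methoxy-6-(methoxymethyl)-4-{[tri(propan-2-yl)silyl]oxy}phenyl]methyl}-3-methyl-1H-isochromen-1-one | COCc1cc(O[Si](C(C)C)(C(C)C)C(C)C)cc(OC)c1Cc1c(O)cc(O)c2c(=O)oc(C)cc12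
F4 | step 12 | 8-hydroxy-5-{[2-methoxy-6-(methoxymethyl)-4-{[tri(propan-2-yl)silyl]oxy}phenyl]methyl}-3-methyl-6-(prop-2-en-1-yloxy)-1H-isochromen-1-one | COCc1cc(O[Si](C(C)C)(C(C)C)C(C)C)cc(OC)c1Cc1c(OCC=C)cc(O)c2c(=O)oc(C)cc12
F5 | step 12 | 8-methoxy-5-{[2-methoxy-6-(methoxymethyl)-4-{[tri(propan-2-yl)silyl]oxy}phenyl]methyl}-3-methyl-6-(prop-2-en-1-yloxy)-1H-isochromen-1-one | COCc1cc(O[Si](C(C)C)(C(C)C)C(C)C)cc(OC)c1Cc1c(OCC=C)cc(OC)c2c(=O)oc(C)cc12
F6 | step 8 | 4-chloro-3-(1,1-dimethoxyethyl)-6-methyl-2H-pyran-2-one | COC(C)(OC)c1c(Cl)cc(C)oc1=O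
F7 | step 9 | 3-acetyl-4-bromo-6-methyl-2H-pyran-2-one | CC(=O)c1c(Br)cc(C)oc1=O
F8 | step 9 | 4-bromo-3-(1-methoxyethenyl)-6-methyl-2H-pyran-2-one | COC(=C)c1c(Br)cc(C)oc1=O
F0 | step 11 | none | none
F9 | step 4 | (2-iodo-3-methoxy-5-{[tri(propan-2-yl)silyl]oxy}phenyl)methanol | OCc1cc(O[Si](C(C)C)(C(C)C)C(C)C)cc(OC)c1I
F10 | step 4 | [4-iodo-3-methoxy-5-(methoxymethyl)phenoxy]tri(propan-2-yl)silane | COCc1cc(O[Si](C(C)C)(C(C)C)C(C)C)cc(OC)c1I
A1 | alternative 1 | methyl 6-methoxy-2-(2-methoxy-2-oxoethyl)-3-{[2-methoxy-6-(methoxymethyl)-4-{[tri(propan-2-yl)silyl]oxy}phenyl]methyl}-4-{[tri(propan-2-yl)silyl]oxy}benzoate | COC(=O)Cc1c(Cc2c(COC)cc(O[Si](C(C)C)(C(C)C)C(C)C)cc2OC)c(O[Si](C(C)C)(C(C)C)C(C)C)cc(OC)c1C(=O)OC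
A2 | alternative 1 | [3-bromo-5-methoxy-2-{[2-methoxy-6-(methoxymethyl)-4-{[tri(propan-2-yl)silyl]oxy}phenyl]methyl}phenoxy]tri(propan-2-yl)silane | COCc1cc(O[Si](C(C)C)(C(C)C)C(C)C)cc(OC)c1Cc1c(Br)cc(OC)cc1O[Si](C(C)C)(C(C)C)C(C)C
A3 | alternative 1 | dimethyl propanedioate | COC(=O)CC(=O)OC
A4 | alternative 2 | methyl 4-hydroxy-2-methoxy-5-{[2-methoxy-6-(methoxymethyl)-4-(methoxymethoxy)phenyl]methyl}-6-[(2-methyl-1,3-dioxolan-2-yl)methyl]benzoate | COC(=O)c1c(OC)cc(O)c(Cc2c(COC)cc(OCOC)cc2OC)c1CC1(C)OCCO1
A5 | alternative 2 | 4-methoxy-6-{1-[2-methoxy-6-(methoxymethyl)-4-(methoxymethoxy)phenyl]-4-(2-methyl-1,3-dioxolan-2-yl)-3-oxobutan-2-yl}-2H-pyran-2-one (racemic) | COc1cc(=O)oc(c1)C(Cc1c(COC)cc(OCOC)cc1OC)C(=O)CC1(C)OCCO1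
A6 | alternative 3 | 5-[4-hydroxy-2-methoxy-6-(methoxymethyl)benzoyl]-8-methoxy-6-(methoxymethoxy)-3-methyl-1H-isochromen-1-one | COCc1cc(O)cc(OC)c1C(=O)c1c(OCOC)cc(OC)c2c(=O)oc(C)cc12
A7 | alternative 3 | 8-methoxy-5-(4-methoxybut-2-ynoyl)-6-(methoxymethoxy)-3-methyl-1H-isochromen-1-one | COCC#CC(=O)c1c(OCOC)cc(OC)c2c(=O)oc(C)cc12
A8 | alternative 3 | [(4,4-dimethoxybuta-1,3-dien-2-yl)oxy]trimethylsilane | COC(OC)=CC(=C)O[Si](C)(C)C
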